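**Plan**
- Retrosynthesis: the two O–CH3 bonds (masked catechol) and the C6–Br bond are cut first. The ring bonds C1–C2 and C5–C6 are then cut together. The CH2–SO2 bond of the side arm and the C–Br and S=O bonds of the diene are cut last.
- Enabling feature: number the benzene ring C1 (CH2SO2CH3), C2 (Br), C3/C4 (OH), C5/C6 (Br). The stretch C2–C5 reads Br/O/O/Br from either end and is the carbon frame of a 2,5-dibromo-3,4-dioxygenated thiophene. C1–C6 is a two-carbon unit at the alkyne level that carries only the sulfone arm.
- Forward: the purchased thiophene ring is brominated and oxidised at sulfur, and the alkyne comes from one sulfinate alkylation. The only carbocycle forms when the five-membered sulfone ring takes up the alkyne and expels SO2.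
- The last bromine enters at the single free ring C–H, and the methyl ethers are then removed.
- Stereochemistry: the target is achiral with no stereocentre. The bridged cycloadduct is a racemic transient whose bridgeheads become planar on aromatisation.

Key step: step 4

Remark: dimethyldioxirane is taken as a separately prepared, titrated acetone solution, and the brominated dialkoxythiophene and its dioxide are assumed to need cold, dark handling and prompt use, since 2,5-dihalo-3,4-dialkoxythiophenes tend to self-couple on storage.

**Step 1**
Reactants: 1 3,4-dimethoxythiophene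
Product: 3 2,5-dibromo-3,4-dimethoxythiophene, via 2-bromo-3,4-dimethoxythiophene 2 (not isolated)
Conditions: NBS (2.05 equiv), DMF, 0 °C, dark
Reagents that add atoms: N-bromosuccinimide, O=C1CCC(=O)N1Br
Why: Electrophilic aromatic substitution with NBS should go to the two free α positions, which are the most nucleophilic carbons of a thiophene, each lie next to a methoxy donor, and are the only ring C–H bonds present.

**Step 2**
Reactants: 3 2,5-dibromo-3,4-dimethoxythiophene
Product: 5 2,5-dibromo-3,4-dimethoxythiophene 1,1-dioxide, via 2,5-dibromo-3,4-dimethoxythiophene 1-oxide 4 (not isolated)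
Conditions: dimethyldioxirane (2.5 equiv, acetone solution), CH2Cl2, −20 → 0 °C; cold evaporation
Reagents that add atoms: dimethyldioxirane, CC1(C)OO1
Why: S-oxidation by oxygen-atom transfer from a dioxirane is an established way to thiophene 1,1-dioxides, halogenated ones included, and the neutral acid-free medium should spare the acid-labile dibromide while the non-aromatic S-oxide 4 is oxidised faster than 3.

**Step 3**
Reactants: 6 propargyl bromide; 7 sodium methanesulfinate
Product: 8 methyl propargyl sulfone (3-(methylsulfonyl)prop-1-yne)
Conditions: DMF, 0 °C → rt; neutral aqueous work-up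
Reagents that add atoms: none
Why: SN2 S-alkylation of the soft sulfinate sulfur by a primary propargylic bromide should give the sulfone, and the sulfinate is too weak a base to shift the alkyne to the allene.

**Step 4**
Reactants: 5 2,5-dibromo-3,4-dimethoxythiophene 1,1-dioxide; 8 methyl propargyl sulfone
Product: 10 1,4-dibromo-2,3-dimethoxy-5-[(methylsulfonyl)methyl]benzene, via bridged 7-thiabicyclo[2.2.1]heptadiene 7,7-dioxide adduct 9 (not isolated)
Conditions: 8 (4 equiv), BHT (cat.), dry PhCl, 125 °C, slow addition of 5, N2 sweep, base-free glassware
Reagents that add atoms: none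
Why: Oxidation at sulfur has removed the aromaticity of the heterocycle, so 5 behaves as a rigid s-cis diene whose α carbons add suprafacially to the C≡C bond of 8 in a concerted [4+2] cycloaddition that makes C1–C2 and C5–C6 (target numbering) in one event and gives the bridged sulfone 9. Adduct 9 holds a 2,5-dihydrothiophene 1,1-dioxide unit inside a strained bicycle and should shed SO2 at once by a thermally allowed cheletropic extrusion, which delivers arene 10 at the right oxidation level without any oxidant and makes the sequence irreversible. The closest known reaction type is the Diels–Alder/SO2-extrusion benzannulation of halogenated thiophene 1,1-dioxides with alkynes. The benzene ring is closed in an intermolecular [4+2] mode, four carbons from the diene and two from the alkyne, while the five-membered sulfur ring is taken apart. No stereocentre has to be controlled, since the two bridgehead centres of racemic 9 become sp2 carbons on loss of SO2. Regiochemistry is moot because 5 has a mirror plane through sulfur and the midpoint of its C3–C4 bond; the selectivity that matters is cross-addition over self-addition of 5, secured by the full substitution of both of its C=C bonds (poor 2π partners), by its slow addition to an excess of 8, and by a base-free medium that keeps 8 from sliding to the allenyl sulfone.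

**Step 5**
Reactants: 10 1,4-dibromo-2,3-dimethoxy-5-[(methylsulfonyl)methyl]benzene
Product: 11 1,2,4-tribromo-5,6-dimethoxy-3-[(methylsulfonyl)methyl]benzene
Conditions: Br2 (1.5 equiv), FeBr3 (10 mol %), CH2Cl2, 0 °C → rt, dark
Reagents that add atoms: bromine, BrBr
Why: Lewis-acid-catalysed electrophilic aromatic bromination can only strike C6, the single ring C–H, which lies para to the C3 methoxy group, and exclusion of light should suppress radical bromination of the CH2 beside the sulfone.

**Step 6**
Reactants: 11 1,2,4-tribromo-5,6-dimethoxy-3-[(methylsulfonyl)methyl]benzene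
Product: 13 3,4,6-tribromo-5-[(methylsulfonyl)methyl]benzene-1,2-diol (target), via cyclic catechol bromoborane 12 (not isolated)
Conditions: BBr3 (3.5 equiv), CH2Cl2, −78 °C → rt; then H2O, 0 °C
Reagents that add atoms: none
Why: In this BBr3 aryl methyl ether cleavage boron binds each methoxy oxygen and bromide removes the methyl group by SN2 to give the cyclic bromoborane 12, which water hydrolyses to the catechol while the aryl bromides and the sulfone stay untouched.

**Compound list**
1 | 3,4-dimethoxythiophene | COc1cscc1OC | starting material
2 | 2-bromo-3,4-dimethoxythiophene | COc1csc(Br)c1OC | intermediate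
3 | 2,5-dibromo-3,4-dimethoxythiophene | COc1c(Br)sc(Br)c1OC | intermediate
4 | 2,5-dibromo-3,4-dimethoxythiophene 1-oxide | COC1=C(Br)S(=O)C(Br)=C1OC | intermediate
5 | 2,5-dibromo-3,4-dimethoxythiophene 1,1-dioxide | COC1=C(Br)S(=O)(=O)C(Br)=C1OC | intermediate
6 | propargyl bromide (3-bromoprop-1-yne) | C#CCBr | starting material
7 | sodium methanesulfinate | CS(=O)[O-].[Na+] | starting material
8 | methyl propargyl sulfone (3-(methylsulfonyl)prop-1-yne) | C#CCS(C)(=O)=O | intermediate
9 | 1,4-dibromo-5,6-dimethoxy-2-[(methylsulfonyl)methyl]-7-thiabicyclo[2.2.1]hepta-2,5-diene 7,7-dioxide (racemic; bridgehead configurations tied by the bridge) | CS(=O)(=O)CC1=CC2(Br)C(OC)=C(OC)C1(Br)S2(=O)=O | intermediate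
10 | 1,4-dibromo-2,3-dimethoxy-5-[(methylsulfonyl)methyl]benzene | CS(=O)(=O)Cc1cc(Br)c(OC)c(OC)c1Br | intermediate
11 | 1,2,4-tribromo-5,6-dimethoxy-3-[(methylsulfonyl)methyl]benzene | CS(=O)(=O)Cc1c(Br)c(Br)c(OC)c(OC)c1Br | intermediate
12 | 2,4,5,7-tetrabromo-6-[(methylsulfonyl)methyl]-1,3,2-benzodioxaborole | CS(=O)(=O)Cc1c(Br)c2OB(Br)Oc2c(Br)c1Br | intermediate
13 | 3,4,6-tribromo-5-[(methylsulfonyl)methyl]benzene-1,2-diol (2,3,6-tribromo-4,5-dihydroxybenzyl methyl sulfone; achiral) | CS(=O)(=O)Cc1c(Br)c(O)c(O)c(Br)c1Br | target

**Step count**
Total step count: 6.
Longest linear sequence: 5 (steps 1, 2, 4, 5, 6). Step 3 is a one-step side branch.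

**Steps most likely to fail**

**Step 2.**
- Risk: the two α-bromines drain the sulfur lone pairs, so oxygen transfer to sulfur may be outrun by attack on the methoxy-bearing C=C bonds. The labile dibromide may also self-couple before it is oxidised.
- Fallback: it sets out from 1 and rejoins at 5, and it brings bromine in only after the sulfur is oxidised.
- Double α-lithiation of 1 (n-BuLi, TMEDA, THF, −78 → 0 °C) and a Me3SiCl quench should give 3,4-dimethoxy-2,5-bis(trimethylsilyl)thiophene F1. Its silyl groups raise the nucleophilicity of sulfur and shield the ring.
- Buffered peracid oxidation (mCPBA, NaHCO3, CH2Cl2) should then give 3,4-dimethoxy-2,5-bis(trimethylsilyl)thiophene 1,1-dioxide F2.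
- Ipso-bromodesilylation of both vinylsilane positions (Br2, AgBF4, CH2Cl2), a known route to 2,5-dibromothiophene dioxides, leads to 5.

**Step 4.**
- Risk: cycloaddition of an unactivated terminal alkyne may be slower than thermal decay of the diene through self-addition or hydrolytic loss of the enol ethers. Long heating may also shift the propargyl sulfone to its allenyl isomer.
- Fallback: it sets out from 5 and rejoins at 10. It lowers the oxidation level of the 2π partner and keeps the same two ring bonds.
- Commercial allyl methyl sulfone, an alkene of the kind that thiophene dioxides take up more readily than alkynes and that cannot isomerise to an allene, is heated in excess with 5 in toluene.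
- The first-formed 1,4-dibromo-2,3-dimethoxy-5-[(methylsulfonyl)methyl]-7-thiabicyclo[2.2.1]hept-2-ene 7,7-dioxide F3 should lose SO2 in the flask. This gives 1,4-dibromo-2,3-dimethoxy-5-[(methylsulfonyl)methyl]cyclohexa-1,3-diene F4.
- Dehydrogenation of F4 with DDQ in warm toluene gives 10.

**Step 5.**
- Risk: the crowded, doubly brominated ring has its methoxy groups twisted out of conjugation and may resist substitution. Forcing conditions could then bring on radical bromination at the CH2 beside the sulfone, or Lewis-acid ether cleavage followed by oxidation.
- Fallback: it sets out from 10 and rejoins at 13. It inverts the order of the last two operations so that a free phenol activates the position.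
- BBr3 in CH2Cl2 should convert 10 through 2,4,7-tribromo-5-[(methylsulfonyl)methyl]-1,3,2-benzodioxaborole F5, hydrolysed on work-up, into 3,6-dibromo-4-[(methylsulfonyl)methyl]benzene-1,2-diol F6.
- The remaining C–H of F6 is para to a hydroxyl group and should brominate with Br2 in AcOH at room temperature without a Lewis acid. A reductive Na2S2O4 wash guards against over-oxidation of the catechol.

**Further compounds**
F1 | step 2 | 3,4-dimethoxy-2,5-bis(trimethylsilyl)thiophene | COc1c([Si](C)(C)C)sc([Si](C)(C)C)c1OC
F2 | step 2 | 3,4-dimethoxy-2,5-bis(trimethylsilyl)thiophene 1,1-dioxide | COC1=C([Si](C)(C)C)S(=O)(=O)C([Si](C)(C)C)=C1OC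
F3 | step 4 | 1,4-dibromo-2,3-dimethoxy-5-[(methylsulfonyl)methyl]-7-thiabicyclo[2.2.1]hept-2-ene 7,7-dioxide (racemic, endo/exo of no consequence, not isolated) | CS(=O)(=O)CC1CC2(Br)C(OC)=C(OC)C1(Br)S2(=O)=O
F4 | step 4 | 1,4-dibromo-2,3-dimethoxy-5-[(methylsulfonyl)methyl]cyclohexa-1,3-diene (racemic) | CS(=O)(=O)CC1CC(Br)=C(OC)C(OC)=C1Br
F5 | step 5 | 2,4,7-tribromo-5-[(methylsulfonyl)methyl]-1,3,2-benzodioxaborole (not isolated) | CS(=O)(=O)Cc1cc(Br)c2OB(Br)Oc2c1Br
F6 | step 5 | 3,6-dibromo-4-[(methylsulfonyl)methyl]benzene-1,2-diol | CS(=O)(=O)Cc1cc(Br)c(O)c(O)c1Br
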